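**Slow stop.** The cedar run slows long before its starting material is used up: 36.0% of the starting material has reacted at 1.00 h and 47.0% at 5.00 h, so I take that first span as the catalyst's working time. Ash, with half the second substrate, has reacted 64.0% at 5.00 h. Between these two runs, less second substrate goes with more conversion, but reagent was not varied in the earlier runs.

| setting | cedar | birch | maple | ash | Saturday's | Monday's | Sunday's | Friday's | Thursday's |
|---|---|---|---|---|---|---|---|---|---|
| starting material | 20 mM | 20 mM | 20 mM | 20 mM | 20 mM (fed, over 3.0 h) | 20 mM (in portions, 3, over 3.0 h) | 20 mM (fed, over 20 min) | 20 mM | 20 mM |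
| second substrate | 10 mM | 10 mM | 10 mM | 5 mM | 10.0 mM | 10.0 mM | 10.0 mM | 10.0 mM | 10.0 mM |
| reagent | 50 mM | 50 mM | 50 mM | 50 mM | 50.0 mM | 50.0 mM | 50.0 mM | 50.0 mM (fed, over 3.0 h) | 50.0 mM |
| free catalyst | 100 µM | 50 µM | 75 µM | 100 µM | 100 µM | 100 µM | 100 µM | 100 µM | 100 µM |
| remark | run made earlier | run made earlier | run made earlier | run made earlier | all else is in the flask from the start; the feed brings no volume worth counting | first portion at the start, last at 3.0 h | all else is in the flask from the start; the feed brings no volume worth counting | all else is in the flask from the start; the feed brings no volume worth counting | everything together at the start |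
| time |  |  |  |  | 5.0 h | 5.0 h | 5.0 h | 5.0 h | 5.0 h |

| run | time / h | target / % | starting material / % |
|---|---|---|---|
| cedar | 1.00 | 16 | 64 |
| cedar | 2.00 | 21 | 58 |
| cedar | 3.00 | 20 | 51 |
| cedar | 4.00 | 19 | 54 |
| cedar | 5.00 | 18 | 53 |
| birch | 0.417 | 10 | 87 |
| birch | 0.833 | 8 | 80 |
| birch | 1.33 | 10 | 75 |
| birch | 2.50 | 12 | 70 |
| birch | 5.00 | 13 | 70 |
| maple | 0.417 | 7 | 78 |
| maple | 0.833 | 14 | 70 |
| maple | 1.33 | 14 | 65 |
| maple | 2.50 | 18 | 61 |
| maple | 5.00 | 12 | 60 |
| ash | 0.417 | 17 | 67 |
| ash | 0.833 | 19 | 51 |
| ash | 1.33 | 25 | 45 |
| ash | 2.50 | 26 | 40 |
| ash | 5.00 | 25 | 36 |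

(readings scatter by 1.5 percentage points)

- the flask with the highest amount of target, in percent of the starting material charged ("all alike" if they lie within 1.5 percentage points) (Saturday's / Monday's / Sunday's / Friday's / Thursday's / all alike)
- final target, as a percentage of the starting material charged, in Saturday's
- final target, as a percentage of the starting material charged, in Monday's
- final target, as a percentage of the starting material charged, in Sunday's
- final target, as a percentage of the starting material charged, in Friday's
- final target, as a percentage of the starting material charged, in Thursday's



**Guard ratio.** I fold the givens into a pure number: for Friday's it is 1.67, the reagent fed during the working time divided by the second substrate charged. I call it the guard ratio, and I guess that reagent protects the catalyst from second substrate. Thursday's, like cedar, holds its reagent from the start and has 5.00; ash has 10.0. Read from the last cedar and ash readings, with their scatter, conversion grows as the ratio to the power 0.445. So Friday's should convert 28.8%, and at cedar's share of target in what reacted it gives 11.0%.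

**Its test.** The number isn't enough. Birch and maple share cedar's ratio, yet they end with 70% and 60% of starting material against cedar's 53%, so the catalyst charge counts too. Saturday's, Monday's and Sunday's also share that ratio, although their starting material goes in over time, so my reckoning stops at Friday's.

**The forecast.** It names Thursday's as best, with 6% for Saturday's, 8% for Monday's, 16% for Sunday's and 18.5% for Thursday's. For Friday's it gives 17%, saying “Reagent was never varied, so Friday is a guess”. My 11.0% stands lower.

**The result.** Thursday's leads with 18.1%; Saturday's gives 5.03%, Monday's 7.51%, Sunday's 15.8% and Friday's 3.48%.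

    reagent + catalyst intermediate B → free catalyst + second product (k = 0.787 L mol⁻¹ s⁻¹)
    target ⇌ isomer of the product (K = 1.55, k = 0.00116 s⁻¹)
    second substrate + free catalyst ⇌ catalyst intermediate B (K = 210 L mol⁻¹, k = 8.01 L mol⁻¹ s⁻¹)
    reagent + catalyst intermediate A ⇌ free catalyst + target (K = 0.132, k = 2.03 L mol⁻¹ s⁻¹)
    starting material + free catalyst ⇌ catalyst intermediate A (K = 150 L mol⁻¹, k = 123 L mol⁻¹ s⁻¹)
    second substrate + catalyst intermediate B → spent catalyst (k = 0.175 L mol⁻¹ s⁻¹)

**The neighbour.** At ratio 1.67, Friday's ends with 8.85% of its starting material no longer there unbound, under my 28.8%. The neighbour is Friday's with 4.0 mM of second substrate, so its ratio is 4.17. The same power gives conversion 43.3% and target 16.6%. That flask ends with 61.0% of its starting material no longer there unbound. Its ratio is lower than Thursday's, yet it ends with more target than Thursday's, at 24.1%.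

The readings are calculated on assumed constants, noise included.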